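**Strategy.** The route rests on detaching ring A of flavanone unit 1 (the 3‑substituted, 4‑hydroxyphenyl unit) from its pyranone. O1–C8a and C4–C4a are made together by annulating an unsymmetrical 3,5‑bis(benzyloxy)benzyne onto an anti β‑hydroxy ester whose C2 and C3 are already set by an auxiliary‑controlled aldol reaction. The step exploits the 1,3‑oxygen pattern of ring A (the C5 oxygen steers the aryne addition so that O1 ends meta and C4 ortho to it) and the aldol relationship O1–C2–C3–C4. Unit 2 travels as an 8‑substituted chromone, made regiospecifically by a Claisen rearrangement. It receives its (2S)‑4‑methoxyphenyl group afterwards by catalytic asymmetric conjugate addition, and hydrogenolysis ends the synthesis.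

Key step: step 12

Conventions and assumptions:
- Unit 1 is the chroman‑4‑one carrying the 4‑hydroxyphenyl group (2R,3S); unit 2 is the chroman‑4‑one carrying the 4‑methoxyphenyl group (2S). The two are joined C3(unit 1)–C8(unit 2).
- Rotation about the C3(unit 1)–C8(unit 2) bond is taken to give equilibrating rotamers, not separable atropisomers, since the target defines three stereocentres only.
- The facial sense of the auxiliary in step 10 and of the ligand in step 13 is assigned from the accepted chelate and enone‑face models, not from a result on these substrates.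

**Step 1**
Reactants: 1 3,5‑bis(benzyloxy)phenol
Product: 2 3,5‑bis(benzyloxy)phenyl N‑isopropylcarbamate
Conditions: i‑PrNCO, Et3N (cat.), CH2Cl2, 23 °C
Reagents that add atoms: isopropyl isocyanate, CC(C)N=C=O
Why: Base‑catalysed addition of the phenol O–H to the isocyanate (carbamoylation) installs a cleavable carbamate that will direct ortho‑metalation.

**Step 2**
Reactants: 2 3,5‑bis(benzyloxy)phenyl N‑isopropylcarbamate
Product: 5 3,5‑bis(benzyloxy)‑2‑(trimethylsilyl)phenyl N‑isopropylcarbamate, via N‑silyl carbamate 3 (not isolated), via C‑silylated N‑silyl carbamate 4 (not isolated)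
Conditions: TBSOTf, TMEDA, Et2O, 0 → 23 °C; n‑BuLi, TMEDA, −78 °C; TMSCl, −78 → 23 °C; aq NaHSO4
Reagents that add atoms: chlorotrimethylsilane, C[Si](C)(C)Cl
Why: In situ N‑silylation masks the N–H so that directed ortho‑metalation occurs at C2 (equivalent to C6), the position flanked by the carbamate and a benzyloxy group, and TMSCl traps the aryllithium before aqueous acid removes the N‑silyl group.

**Step 3**
Reactants: 5 3,5‑bis(benzyloxy)‑2‑(trimethylsilyl)phenyl N‑isopropylcarbamate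
Product: 7 3,5‑bis(benzyloxy)‑2‑(trimethylsilyl)phenyl trifluoromethanesulfonate, via silylphenol 6 (not isolated)
Conditions: DBU, Et2NH, MeCN, 40 °C; then PhNTf2, 23 °C
Reagents that add atoms: N‑phenylbis(trifluoromethanesulfonimide), O=S(=O)(N(c1ccccc1)S(=O)(=O)C(F)(F)F)C(F)(F)F
Why: Base‑induced E1cB loss of isopropyl isocyanate (trapped by Et2NH as a urea) frees the hindered phenoxide, which is triflated in the same flask to give the o‑silylaryl triflate aryne precursor.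

**Step 4**
Reactants: 8 1‑[2,4‑bis(benzyloxy)‑6‑hydroxyphenyl]ethan‑1‑one; 9 allyl bromide
Product: 10 1‑[2‑(allyloxy)‑4,6‑bis(benzyloxy)phenyl]ethan‑1‑one
Conditions: K2CO3, DMF, 60 °C
Reagents that add atoms: none
Why: Williamson etherification of the only free phenol prepares the allyl aryl ether for rearrangement.

**Step 5**
Reactants: 10 1‑[2‑(allyloxy)‑4,6‑bis(benzyloxy)phenyl]ethan‑1‑one
Product: 12 1‑[3‑allyl‑4,6‑bis(benzyloxy)‑2‑hydroxyphenyl]ethan‑1‑one, via Claisen dienone 11 (not isolated)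
Conditions: PhNEt2, 190 °C
Reagents that add atoms: none
Why: The aromatic Claisen rearrangement can deliver the allyl group only to C3, the single free ortho position of the ether, and enolisation restores the phenol, which fixes the later C8 attachment of unit 2 without a 6/8 regiochemical question.

**Step 6**
Reactants: 12 1‑[3‑allyl‑4,6‑bis(benzyloxy)‑2‑hydroxyphenyl]ethan‑1‑one
Product: 14 8‑allyl‑5,7‑bis(benzyloxy)‑4H‑chromen‑4‑one, via enaminone 13 (not isolated)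
Conditions: DMF‑DMA, toluene, 100 °C; then conc. HCl, CH2Cl2, 23 °C
Reagents that add atoms: N,N‑dimethylformamide dimethyl acetal, COC(OC)N(C)C
Why: Condensation of the methyl ketone with DMF‑DMA gives the β‑dimethylaminoenone, and acid triggers conjugate addition of the ortho hydroxyl with loss of dimethylamine (enaminone route to chromones).

**Step 7**
Reactants: 14 8‑allyl‑5,7‑bis(benzyloxy)‑4H‑chromen‑4‑one
Product: 15 2‑[5,7‑bis(benzyloxy)‑4‑oxo‑4H‑chromen‑8‑yl]acetaldehyde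
Conditions: OsO4 (2 mol %), NaIO4, 2,6‑lutidine, dioxane/H2O, 23 °C
Reagents that add atoms: osmium tetroxide, O=[Os](=O)(=O)=O; sodium periodate, [Na+].[O-]I(=O)(=O)=O
Why: Lemieux–Johnson oxidation, in which OsO4 dihydroxylates the electron‑richer terminal alkene in preference to the chromone C2=C3 vinylogous ester and periodate cleaves the diol.

**Step 8**
Reactants: 15 2‑[5,7‑bis(benzyloxy)‑4‑oxo‑4H‑chromen‑8‑yl]acetaldehyde
Product: 16 2‑[5,7‑bis(benzyloxy)‑4‑oxo‑4H‑chromen‑8‑yl]acetic acid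
Conditions: NaClO2, NaH2PO4, 2‑methyl‑2‑butene, t‑BuOH/H2O, 23 °C
Reagents that add atoms: sodium chlorite, [Na+].[O-]Cl=O
Why: Pinnick oxidation converts the aldehyde into the acid under buffered conditions, with the alkene scavenging hypochlorite so that the chromone and benzyl ethers are spared.

**Step 9**
Reactants: 16 2‑[5,7‑bis(benzyloxy)‑4‑oxo‑4H‑chromen‑8‑yl]acetic acid; 17 (R)‑4‑benzyloxazolidin‑2‑one
Product: 19 (R)‑4‑benzyl‑3‑{2‑[5,7‑bis(benzyloxy)‑4‑oxo‑4H‑chromen‑8‑yl]acetyl}oxazolidin‑2‑one, via mixed pivalic anhydride 18 (not isolated)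
Conditions: PivCl, Et3N, THF, −20 °C; then 17, LiCl, 23 °C
Reagents that add atoms: none
Why: N‑Acylation of the oxazolidinone through the mixed pivalic anhydride (LiCl/Et3N protocol) avoids strong base that could attack the chromone.

**Step 10**
Reactants: 19 (R)‑4‑benzyl‑3‑{2‑[5,7‑bis(benzyloxy)‑4‑oxo‑4H‑chromen‑8‑yl]acetyl}oxazolidin‑2‑one; 20 4‑(benzyloxy)benzaldehyde
Product: 22 (R)‑4‑benzyl‑3‑[(2S,3R)‑3‑[4‑(benzyloxy)phenyl]‑2‑[5,7‑bis(benzyloxy)‑4‑oxo‑4H‑chromen‑8‑yl]‑3‑hydroxypropanoyl]oxazolidin‑2‑one, via O‑trimethylsilyl aldol adduct 21 (not isolated)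
Conditions: MgCl2 (0.3 equiv), Et3N, TMSCl, EtOAc, 23 °C; then TFA, MeOH
Reagents that add atoms: none
Why: Evans magnesium halide‑catalysed direct anti‑aldol reaction, in which soft enolisation gives a magnesium‑chelated Z‑enolate that should add to the aldehyde on the face opposite the benzyl group of the (R)‑auxiliary (the sense of Evans alkylations) through a boat‑like transition state, with TMSCl turning the catalyst over, so that (2S,3R) is set in one step.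

**Step 11**
Reactants: 22 (R)‑4‑benzyl‑3‑[(2S,3R)‑3‑[4‑(benzyloxy)phenyl]‑2‑[5,7‑bis(benzyloxy)‑4‑oxo‑4H‑chromen‑8‑yl]‑3‑hydroxypropanoyl]oxazolidin‑2‑one
Product: 23 methyl (2S,3R)‑3‑[4‑(benzyloxy)phenyl]‑2‑[5,7‑bis(benzyloxy)‑4‑oxo‑4H‑chromen‑8‑yl]‑3‑hydroxypropanoate
Conditions: Sm(OTf)3 (0.3 equiv), MeOH/CH2Cl2, 23 °C
Reagents that add atoms: methanol, CO
Why: Lewis acid‑catalysed methanolysis, in which Sm(OTf)3 chelates the imide and activates its exocyclic carbonyl under neutral conditions, so that the base‑labile aldol and the acidic α‑aryl stereocentre should survive while the auxiliary is released.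

**Step 12**
Reactants: 23 methyl (2S,3R)‑3‑[4‑(benzyloxy)phenyl]‑2‑[5,7‑bis(benzyloxy)‑4‑oxo‑4H‑chromen‑8‑yl]‑3‑hydroxypropanoate; 7 3,5‑bis(benzyloxy)‑2‑(trimethylsilyl)phenyl trifluoromethanesulfonate
Product: 25 (2R,3S)‑5,7‑bis(benzyloxy)‑2‑[4‑(benzyloxy)phenyl]‑3‑[5,7‑bis(benzyloxy)‑4‑oxo‑4H‑chromen‑8‑yl]chroman‑4‑one, via 3,5‑bis(benzyloxy)benzyne 24 (not isolated)
Conditions: CsF (4 equiv), MeCN/THF, 0 → 23 °C, 7 (2 equiv) added slowly
Reagents that add atoms: none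
Why: Proposed new method: fluoride converts 7 into aryne 24 and, as a hydrogen‑bonded base, activates the secondary hydroxyl of 23, whose oxygen adds to the aryne carbon remote from the 3‑benzyloxy group; the aryl anion so formed, ortho to that benzyloxy group, is acylated intramolecularly by the methyl ester with loss of methoxide, so that O1–C8a and C4–C4a of ring A of unit 1 form in one operation. The closest known reactions are the fluoride‑mediated annulation of arynes with methyl salicylates to xanthones (phenoxide addition, then ester capture), the analogous acridone synthesis from methyl anthranilates and the O–H insertion of arynes into alcohols; an aliphatic β‑hydroxy ester has not been shown as the partner. The pyranone ring closes by 6‑exo‑trig attack of the aryl carbanion on the ester carbonyl (addition–elimination). No stereocentre is created: C2 and C3 are carried over from the anti‑aldol adduct because no bond to either is broken, and the 2,3‑trans arrangement is also the thermodynamic one should C3 epimerise. The step needs regioselective aryne addition, secured by the inductive and distortion effect of the 3‑benzyloxy group, which places oxygen meta and the acyl group ortho to it (the 5,7‑pattern). It also needs acyl capture to outrun proton transfer and retro‑aldol cleavage, which the six‑membered transition state, the absence of any base stronger than fluoride and the slow release of the aryne are meant to secure.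

**Step 13**
Reactants: 25 (2R,3S)‑5,7‑bis(benzyloxy)‑2‑[4‑(benzyloxy)phenyl]‑3‑[5,7‑bis(benzyloxy)‑4‑oxo‑4H‑chromen‑8‑yl]chroman‑4‑one; 26 (4‑methoxyphenyl)boronic acid
Product: 27 (2R,3S)‑5,7‑bis(benzyloxy)‑2‑[4‑(benzyloxy)phenyl]‑3‑[(2S)‑5,7‑bis(benzyloxy)‑2‑(4‑methoxyphenyl)‑4‑oxochroman‑8‑yl]chroman‑4‑one
Conditions: Pd(OCOCF3)2 (10 mol %), (R)‑4‑tert‑butyl‑2‑(pyridin‑2‑yl)‑4,5‑dihydrooxazole (12 mol %), NH4PF6, H2O, ClCH2CH2Cl, 60 °C
Reagents that add atoms: none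
Why: Asymmetric conjugate addition of an arylboronic acid to a chromone, in which cationic divalent palladium transmetalates with the boronic acid, the aryl–palladium species inserts the chromone C2=C3 bond on the face dictated by the tert‑butyl group of the (R)‑ligand and water protonates the palladium enolate, so that the (2S) centre of unit 2 should be set under catalyst control.

**Step 14**
Reactants: 27 (2R,3S)‑5,7‑bis(benzyloxy)‑2‑[4‑(benzyloxy)phenyl]‑3‑[(2S)‑5,7‑bis(benzyloxy)‑2‑(4‑methoxyphenyl)‑4‑oxochroman‑8‑yl]chroman‑4‑one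
Product: 28 (2R,3S)‑5,7‑dihydroxy‑2‑(4‑hydroxyphenyl)‑3‑[(2S)‑5,7‑dihydroxy‑2‑(4‑methoxyphenyl)‑4‑oxochroman‑8‑yl]chroman‑4‑one (CNP0140544.1)
Conditions: H2 (1 atm), Pd/C, EtOAc/MeOH, 23 °C
Reagents that add atoms: none
Why: Heterogeneous hydrogenolysis of the five benzyl ethers under neutral conditions should leave both chromanone carbonyls, the aryl methyl ether and the three stereocentres untouched.

**Compound list**

1 | 3,5‑bis(benzyloxy)phenol | Oc1cc(OCc2ccccc2)cc(OCc2ccccc2)c1 | starting material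
2 | 3,5‑bis(benzyloxy)phenyl N‑isopropylcarbamate | CC(C)NC(=O)Oc1cc(OCc2ccccc2)cc(OCc2ccccc2)c1 | intermediate
3 | 3,5‑bis(benzyloxy)phenyl N‑(tert‑butyldimethylsilyl)‑N‑isopropylcarbamate | CC(C)N(C(=O)Oc1cc(OCc2ccccc2)cc(OCc2ccccc2)c1)[Si](C)(C)C(C)(C)C | intermediate
4 | 3,5‑bis(benzyloxy)‑2‑(trimethylsilyl)phenyl N‑(tert‑butyldimethylsilyl)‑N‑isopropylcarbamate | CC(C)N(C(=O)Oc1cc(OCc2ccccc2)cc(OCc2ccccc2)c1[Si](C)(C)C)[Si](C)(C)C(C)(C)C | intermediate
5 | 3,5‑bis(benzyloxy)‑2‑(trimethylsilyl)phenyl N‑isopropylcarbamate | CC(C)NC(=O)Oc1cc(OCc2ccccc2)cc(OCc2ccccc2)c1[Si](C)(C)C | intermediate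
6 | 3,5‑bis(benzyloxy)‑2‑(trimethylsilyl)phenol | C[Si](C)(C)c1c(O)cc(OCc2ccccc2)cc1OCc1ccccc1 | intermediate
7 | 3,5‑bis(benzyloxy)‑2‑(trimethylsilyl)phenyl trifluoromethanesulfonate | C[Si](C)(C)c1c(OS(=O)(=O)C(F)(F)F)cc(OCc2ccccc2)cc1OCc1ccccc1 | intermediate
8 | 1‑[2,4‑bis(benzyloxy)‑6‑hydroxyphenyl]ethan‑1‑one | CC(=O)c1c(O)cc(OCc2ccccc2)cc1OCc1ccccc1 | starting material
9 | allyl bromide | C=CCBr | starting material
10 | 1‑[2‑(allyloxy)‑4,6‑bis(benzyloxy)phenyl]ethan‑1‑one | CC(=O)c1c(OCC=C)cc(OCc2ccccc2)cc1OCc1ccccc1 | intermediate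
11 | 2‑acetyl‑6‑allyl‑3,5‑bis(benzyloxy)cyclohexa‑2,4‑dien‑1‑one (Claisen dienone) | CC(=O)C1=C(OCc2ccccc2)C=C(OCc2ccccc2)C(CC=C)C1=O | intermediate
12 | 1‑[3‑allyl‑4,6‑bis(benzyloxy)‑2‑hydroxyphenyl]ethan‑1‑one | CC(=O)c1c(O)c(CC=C)c(OCc2ccccc2)cc1OCc1ccccc1 | intermediate
13 | (E)‑1‑[3‑allyl‑4,6‑bis(benzyloxy)‑2‑hydroxyphenyl]‑3‑(dimethylamino)prop‑2‑en‑1‑one | CN(C)/C=C/C(=O)c1c(O)c(CC=C)c(OCc2ccccc2)cc1OCc1ccccc1 | intermediate
14 | 8‑allyl‑5,7‑bis(benzyloxy)‑4H‑chromen‑4‑one | C=CCc1c(OCc2ccccc2)cc(OCc2ccccc2)c2c(=O)ccoc12 | intermediate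
15 | 2‑[5,7‑bis(benzyloxy)‑4‑oxo‑4H‑chromen‑8‑yl]acetaldehyde | O=CCc1c(OCc2ccccc2)cc(OCc2ccccc2)c2c(=O)ccoc12 | intermediate
16 | 2‑[5,7‑bis(benzyloxy)‑4‑oxo‑4H‑chromen‑8‑yl]acetic acid | OC(=O)Cc1c(OCc2ccccc2)cc(OCc2ccccc2)c2c(=O)ccoc12 | intermediate
17 | (R)‑4‑benzyloxazolidin‑2‑one | O=C1N[C@H](Cc2ccccc2)CO1 | starting material
18 | 2‑[5,7‑bis(benzyloxy)‑4‑oxo‑4H‑chromen‑8‑yl]acetic pivalic anhydride | CC(C)(C)C(=O)OC(=O)Cc1c(OCc2ccccc2)cc(OCc2ccccc2)c2c(=O)ccoc12 | intermediate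
19 | (R)‑4‑benzyl‑3‑{2‑[5,7‑bis(benzyloxy)‑4‑oxo‑4H‑chromen‑8‑yl]acetyl}oxazolidin‑2‑one | O=C(Cc1c(OCc2ccccc2)cc(OCc2ccccc2)c2c(=O)ccoc12)N1C(=O)OC[C@H]1Cc1ccccc1 | intermediate
20 | 4‑(benzyloxy)benzaldehyde | O=Cc1ccc(OCc2ccccc2)cc1 | starting material
21 | O‑trimethylsilyl ether of 22 | O=C([C@@H](c1c(OCc2ccccc2)cc(OCc2ccccc2)c2c(=O)ccoc12)[C@@H](O[Si](C)(C)C)c1ccc(OCc2ccccc2)cc1)N1C(=O)OC[C@H]1Cc1ccccc1 | intermediate
22 | (R)‑4‑benzyl‑3‑[(2S,3R)‑3‑[4‑(benzyloxy)phenyl]‑2‑[5,7‑bis(benzyloxy)‑4‑oxo‑4H‑chromen‑8‑yl]‑3‑hydroxypropanoyl]oxazolidin‑2‑one | O=C([C@@H](c1c(OCc2ccccc2)cc(OCc2ccccc2)c2c(=O)ccoc12)[C@@H](O)c1ccc(OCc2ccccc2)cc1)N1C(=O)OC[C@H]1Cc1ccccc1 | intermediate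
23 | methyl (2S,3R)‑3‑[4‑(benzyloxy)phenyl]‑2‑[5,7‑bis(benzyloxy)‑4‑oxo‑4H‑chromen‑8‑yl]‑3‑hydroxypropanoate | COC(=O)[C@@H](c1c(OCc2ccccc2)cc(OCc2ccccc2)c2c(=O)ccoc12)[C@@H](O)c1ccc(OCc2ccccc2)cc1 | intermediate
24 | 3,5‑bis(benzyloxy)benzyne | C1#CC(OCc2ccccc2)=CC(OCc2ccccc2)=C1 | intermediate
25 | (2R,3S)‑5,7‑bis(benzyloxy)‑2‑[4‑(benzyloxy)phenyl]‑3‑[5,7‑bis(benzyloxy)‑4‑oxo‑4H‑chromen‑8‑yl]chroman‑4‑one | O=c1ccoc2c([C@@H]3C(=O)c4c(OCc5ccccc5)cc(OCc5ccccc5)cc4O[C@H]3c3ccc(OCc4ccccc4)cc3)c(OCc3ccccc3)cc(OCc3ccccc3)c12 | intermediate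
26 | (4‑methoxyphenyl)boronic acid | COc1ccc(B(O)O)cc1 | starting material
27 | (2R,3S)‑5,7‑bis(benzyloxy)‑2‑[4‑(benzyloxy)phenyl]‑3‑[(2S)‑5,7‑bis(benzyloxy)‑2‑(4‑methoxyphenyl)‑4‑oxochroman‑8‑yl]chroman‑4‑one | COc1ccc([C@@H]2CC(=O)c3c(OCc4ccccc4)cc(OCc4ccccc4)c([C@@H]4C(=O)c5c(OCc6ccccc6)cc(OCc6ccccc6)cc5O[C@H]4c4ccc(OCc5ccccc5)cc4)c3O2)cc1 | intermediate
28 | (2R,3S)‑5,7‑dihydroxy‑2‑(4‑hydroxyphenyl)‑3‑[(2S)‑5,7‑dihydroxy‑2‑(4‑methoxyphenyl)‑4‑oxochroman‑8‑yl]chroman‑4‑one | COc1ccc([C@@H]2CC(=O)c3c(O)cc(O)c([C@@H]4C(=O)c5c(O)cc(O)cc5O[C@H]4c4ccc(O)cc4)c3O2)cc1 | target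

**Step count and risks**

Total step count: 14 (steps 1–3 make the aryne precursor; steps 4–14 are the main line).
Longest linear sequence: 11 steps (8 → 28, steps 4–14).

Steps most likely to fail:

1. Step 12 (proposed new method). What may go wrong: the hindered secondary hydroxyl may add too slowly to the aryne, a proton may reach the aryl anion before the ester does (leaving an uncyclised aryl ether), or the fluoride‑activated hydroxy ester may fragment by retro‑aldol cleavage. The fallback uses known chemistry, sets out from acid 16 (with 20 and 7) and comes back to the route at 27. It gives up the preformed stereocentres and makes the same two bonds by the known C–O insertion of arynes into carboxylic acids followed by oxa‑Michael closure. Perkin condensation of 16 with 20 (Ac2O, Et3N, 110 °C) should give (E)‑2‑[5,7‑bis(benzyloxy)‑4‑oxo‑4H‑chromen‑8‑yl]‑3‑[4‑(benzyloxy)phenyl]acrylic acid F1. Heating F1 with 7 and CsF in THF (sealed tube, about 125 °C) should add the carboxylate to aryne 24 at the carbon remote from the benzyloxy group, and acyl migration to the aryl anion should give (E)‑1‑[2,4‑bis(benzyloxy)‑6‑hydroxyphenyl]‑2‑[5,7‑bis(benzyloxy)‑4‑oxo‑4H‑chromen‑8‑yl]‑3‑[4‑(benzyloxy)phenyl]prop‑2‑en‑1‑one F2. F2 should close in the flask by 6‑endo‑trig oxa‑Michael addition to the thermodynamically favoured racemic trans‑chromanone F3. Resolution is deferred: arylation of F3 under the conditions of step 13 should give 27 together with the (2S,3R)‑unit 1, (2S)‑unit 2 diastereomer F4. The two differ as diastereomers and should be separable on silica or by preparative HPLC.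

2. Step 10. What may go wrong: the di‑ortho‑substituted aryl enolate may add slowly to the electron‑rich aldehyde, the chromone carbonyl may sequester MgCl2, or anti and facial selectivity may erode. The fallback sets out from imide 19 and comes back at 25. A boron‑mediated Evans syn‑aldol reaction of 19 with 20 (Bu2BOTf, i‑Pr2NEt, CH2Cl2, −78 → 0 °C; closed Zimmerman–Traxler transition state of the Z‑boron enolate) should give (R)‑4‑benzyl‑3‑[(2R,3R)‑3‑[4‑(benzyloxy)phenyl]‑2‑[5,7‑bis(benzyloxy)‑4‑oxo‑4H‑chromen‑8‑yl]‑3‑hydroxypropanoyl]oxazolidin‑2‑one F5. F5 has the required carbinol configuration but the opposite α‑configuration. Methanolysis as in step 11 should give methyl (2R,3R)‑3‑[4‑(benzyloxy)phenyl]‑2‑[5,7‑bis(benzyloxy)‑4‑oxo‑4H‑chromen‑8‑yl]‑3‑hydroxypropanoate F6, and annulation as in step 12 should give the 2,3‑cis chromanone (2R,3R)‑5,7‑bis(benzyloxy)‑2‑[4‑(benzyloxy)phenyl]‑3‑[5,7‑bis(benzyloxy)‑4‑oxo‑4H‑chromen‑8‑yl]chroman‑4‑one F7. Equilibration of the acidic C3–H of F7 (Et3N or catalytic DBU, CH2Cl2, 23 °C) to the more stable trans isomer should then give 25.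

3. Step 13. What may go wrong: insertion into the electron‑rich, 8‑substituted chromone may be slow enough for protodeboronation of the boronic acid to win, or the stereocentres of unit 1 may oppose the catalyst (mismatched double stereodifferentiation) and lower facial selectivity. The fallback sets out from imide 19 and comes back at 27. It sets the unit 2 stereocentre on the small chromone before the fragments are joined. Arylation of 19 with 26 under the conditions of step 13 should give (R)‑4‑benzyl‑3‑{2‑[(2S)‑5,7‑bis(benzyloxy)‑2‑(4‑methoxyphenyl)‑4‑oxochroman‑8‑yl]acetyl}oxazolidin‑2‑one F8. The magnesium‑catalysed anti‑aldol reaction with 20 as in step 10 should pass through the O‑trimethylsilyl aldol adduct F9 and give (R)‑4‑benzyl‑3‑[(2S,3R)‑3‑[4‑(benzyloxy)phenyl]‑2‑[(2S)‑5,7‑bis(benzyloxy)‑2‑(4‑methoxyphenyl)‑4‑oxochroman‑8‑yl]‑3‑hydroxypropanoyl]oxazolidin‑2‑one F10. Methanolysis as in step 11 should give methyl (2S,3R)‑3‑[4‑(benzyloxy)phenyl]‑2‑[(2S)‑5,7‑bis(benzyloxy)‑2‑(4‑methoxyphenyl)‑4‑oxochroman‑8‑yl]‑3‑hydroxypropanoate F11, and annulation with 7 and CsF as in step 12 should give 27 directly.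

**Further compounds**

F1 | step 12 | (E)‑2‑[5,7‑bis(benzyloxy)‑4‑oxo‑4H‑chromen‑8‑yl]‑3‑[4‑(benzyloxy)phenyl]acrylic acid | OC(=O)/C(=C/c1ccc(OCc2ccccc2)cc1)c1c(OCc2ccccc2)cc(OCc2ccccc2)c2c(=O)ccoc12
F2 | step 12 | (E)‑1‑[2,4‑bis(benzyloxy)‑6‑hydroxyphenyl]‑2‑[5,7‑bis(benzyloxy)‑4‑oxo‑4H‑chromen‑8‑yl]‑3‑[4‑(benzyloxy)phenyl]prop‑2‑en‑1‑one | O=C(c1c(O)cc(OCc2ccccc2)cc1OCc1ccccc1)/C(=C/c1ccc(OCc2ccccc2)cc1)c1c(OCc2ccccc2)cc(OCc2ccccc2)c2c(=O)ccoc12
F3 | step 12 | racemic trans‑5,7‑bis(benzyloxy)‑2‑[4‑(benzyloxy)phenyl]‑3‑[5,7‑bis(benzyloxy)‑4‑oxo‑4H‑chromen‑8‑yl]chroman‑4‑one (both enantiomers) | O=c1ccoc2c([C@@H]3C(=O)c4c(OCc5ccccc5)cc(OCc5ccccc5)cc4O[C@H]3c3ccc(OCc4ccccc4)cc3)c(OCc3ccccc3)cc(OCc3ccccc3)c12.O=c1ccoc2c([C@H]3C(=O)c4c(OCc5ccccc5)cc(OCc5ccccc5)cc4O[C@@H]3c3ccc(OCc4ccccc4)cc3)c(OCc3ccccc3)cc(OCc3ccccc3)c12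
F4 | step 12 | (2S,3R)‑5,7‑bis(benzyloxy)‑2‑[4‑(benzyloxy)phenyl]‑3‑[(2S)‑5,7‑bis(benzyloxy)‑2‑(4‑methoxyphenyl)‑4‑oxochroman‑8‑yl]chroman‑4‑one | COc1ccc([C@@H]2CC(=O)c3c(OCc4ccccc4)cc(OCc4ccccc4)c([C@H]4C(=O)c5c(OCc6ccccc6)cc(OCc6ccccc6)cc5O[C@@H]4c4ccc(OCc5ccccc5)cc4)c3O2)cc1
F5 | step 10 | (R)‑4‑benzyl‑3‑[(2R,3R)‑3‑[4‑(benzyloxy)phenyl]‑2‑[5,7‑bis(benzyloxy)‑4‑oxo‑4H‑chromen‑8‑yl]‑3‑hydroxypropanoyl]oxazolidin‑2‑one | O=C([C@H](c1c(OCc2ccccc2)cc(OCc2ccccc2)c2c(=O)ccoc12)[C@@H](O)c1ccc(OCc2ccccc2)cc1)N1C(=O)OC[C@H]1Cc1ccccc1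
F6 | step 10 | methyl (2R,3R)‑3‑[4‑(benzyloxy)phenyl]‑2‑[5,7‑bis(benzyloxy)‑4‑oxo‑4H‑chromen‑8‑yl]‑3‑hydroxypropanoate | COC(=O)[C@H](c1c(OCc2ccccc2)cc(OCc2ccccc2)c2c(=O)ccoc12)[C@@H](O)c1ccc(OCc2ccccc2)cc1
F7 | step 10 | (2R,3R)‑5,7‑bis(benzyloxy)‑2‑[4‑(benzyloxy)phenyl]‑3‑[5,7‑bis(benzyloxy)‑4‑oxo‑4H‑chromen‑8‑yl]chroman‑4‑one (2,3‑cis) | O=c1ccoc2c([C@H]3C(=O)c4c(OCc5ccccc5)cc(OCc5ccccc5)cc4O[C@H]3c3ccc(OCc4ccccc4)cc3)c(OCc3ccccc3)cc(OCc3ccccc3)c12
F8 | step 13 | (R)‑4‑benzyl‑3‑{2‑[(2S)‑5,7‑bis(benzyloxy)‑2‑(4‑methoxyphenyl)‑4‑oxochroman‑8‑yl]acetyl}oxazolidin‑2‑one | COc1ccc([C@@H]2CC(=O)c3c(OCc4ccccc4)cc(OCc4ccccc4)c(CC(=O)N4C(=O)OC[C@H]4Cc4ccccc4)c3O2)cc1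
F9 | step 13 | O‑trimethylsilyl ether of F10 | COc1ccc([C@@H]2CC(=O)c3c(OCc4ccccc4)cc(OCc4ccccc4)c([C@@H]([C@@H](O[Si](C)(C)C)c4ccc(OCc5ccccc5)cc4)C(=O)N4C(=O)OC[C@H]4Cc4ccccc4)c3O2)cc1
F10 | step 13 | (R)‑4‑benzyl‑3‑[(2S,3R)‑3‑[4‑(benzyloxy)phenyl]‑2‑[(2S)‑5,7‑bis(benzyloxy)‑2‑(4‑methoxyphenyl)‑4‑oxochroman‑8‑yl]‑3‑hydroxypropanoyl]oxazolidin‑2‑one | COc1ccc([C@@H]2CC(=O)c3c(OCc4ccccc4)cc(OCc4ccccc4)c([C@@H]([C@@H](O)c4ccc(OCc5ccccc5)cc4)C(=O)N4C(=O)OC[C@H]4Cc4ccccc4)c3O2)cc1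
F11 | step 13 | methyl (2S,3R)‑3‑[4‑(benzyloxy)phenyl]‑2‑[(2S)‑5,7‑bis(benzyloxy)‑2‑(4‑methoxyphenyl)‑4‑oxochroman‑8‑yl]‑3‑hydroxypropanoate | COc1ccc([C@@H]2CC(=O)c3c(OCc4ccccc4)cc(OCc4ccccc4)c([C@@H]([C@@H](O)c4ccc(OCc5ccccc5)cc4)C(=O)OC)c3O2)cc1
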